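**Plan**
- Numbering used here: five-membered ring C1(H)–C2H2–C3(OH)–C4(=CH2)–C5(H); seven-membered ring C5–C6(OH)–C7–C8H2–C9(OH)–C10(=CH2)–C1; side chain C11(Me)–C12(OAc)–C13–C14=C15 on C7.
- Cuts, in order: acetate and C14=C15 (cross-metathesis), C12–C13 (allylboration of a lactol), C10=CH2 and C9–O (both from a C10 ketone), C1–C2 (ring-closing enolate alkylation), C4–C5 (conjugate addition), then the C6–O/C12 lactone, C11–Me and C7–C11, back to a meso cycloheptenediol diacetate.
- Enabling feature: C10, the seven-membered-ring carbon between ring-fusion C1 and carbinol C9, is carried as a ketone. As the C1=C5 enone it takes up C4 at C5; as the enolate it joins C1 to C2 (a CH2Cl next to the C3 silyloxy carbon); it lets C1 settle to the trans ring fusion, steers oxygenation of C9, and is finally methylenated.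
- Forward: cycloheptadiene → seven-membered ring with a cis-fused γ-lactone (C6–O, C7, C11, C12) → C10 ketone with C1=C5 enone → five-membered ring closed at C1–C2 (C2, C3, C4 all from glyceraldehyde) → C9–OH and C10=CH2 → side chain grown from the lactone.
- Stereochemistry: C6 by enzymatic desymmetrization; C7 by suprafacial Johnson–Claisen transfer; C11 by convex-face lactone methylation; C3 from (S)-glyceraldehyde acetonide; C5 by addition anti to the lactone; C1 by equilibration; C9 by enolate oxygenation; C12 by reagent-controlled allylboration.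

Key step: step 15

Assumption: the hydrolase of step 2 is taken to give the (1S,4R)-monoacetate; an enzyme of the opposite sense would be replaced by lipase-catalysed monoacetylation of the meso diol with vinyl acetate, which leads to the same enantiomer.

Step 1
Reactants: 1 cyclohepta-1,3-diene
Product: 2 cis-cyclohept-2-ene-1,4-diyl diacetate (meso)
Conditions: Pd(OAc)2 (5 mol%), LiCl (cat.), LiOAc, p-benzoquinone, AcOH, rt
Reagents that add atoms: acetic acid CC(=O)O
Why: Palladium-catalysed 1,4-diacetoxylation of the 1,3-diene through a π-allylpalladium intermediate should, with catalytic chloride, place both acetates on the same face and give the meso cis-diacetate.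

Step 2
Reactants: 2 cis-cyclohept-2-ene-1,4-diyl diacetate
Product: 3 (1S,4R)-4-hydroxycyclohept-2-en-1-yl acetate
Conditions: electric eel acetylcholinesterase, aqueous phosphate buffer (pH 7), rt
Reagents that add atoms: none
Why: Enzymatic desymmetrization (hydrolysis of one enantiotopic acetate of the meso diester) sets the absolute configuration of the acetoxy carbon, the later C6, and frees the C9 hydroxyl for the rearrangement.

Step 3
Reactants: 3 (1S,4R)-4-hydroxycyclohept-2-en-1-yl acetate
Product: 5 cis-fused lactone (3aR,8aS)-3,3a,6,7,8,8a-hexahydro-2H-cyclohepta[b]furan-2-one, via acetoxy ethyl ester 4 (not isolated)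
Conditions: MeC(OEt)3, EtCO2H (cat.), 140 °C; then K2CO3 (cat.), MeOH, rt; work-up at pH 3
Reagents that add atoms: triethyl orthoacetate CCOC(C)(OCC)OCC
Why: Johnson–Claisen rearrangement of the ketene acetal formed on the free allylic hydroxyl delivers the CH2CO2Et unit suprafacially to C7, hence cis to the C6 acetoxy group, and methanolysis of that acetate lets the cis γ-hydroxy ester close to the cis-fused γ-lactone.

Step 4
Reactants: 5 cis-fused lactone
Product: 6 (3S,3aS,8aS)-3-methyl-3,3a,6,7,8,8a-hexahydro-2H-cyclohepta[b]furan-2-one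
Conditions: LiN(iPr)2, THF, −78 °C; MeI, −78 → −40 °C
Reagents that add atoms: iodomethane CI
Why: Alkylation of the lactone enolate on the convex face of the cis-fused bicycle puts the C11 methyl trans to the C7–C8 bond, which is the configuration of the target.

Step 5
Reactants: 6 methyl lactone
Product: 7 enone lactone (C10 ketone conjugated with C8=C9; 3-methyl-3,3a,8,8a-tetrahydro-2H-cyclohepta[b]furan-2,6(7H)-dione)
Conditions: Rh2(cap)4 (cap = caprolactamate, 1 mol%), t-BuOOH (70% in water), CH2Cl2, rt
Reagents that add atoms: tert-butyl hydroperoxide CC(C)(C)OO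
Why: Dirhodium-catalysed allylic C–H oxidation (tert-butylperoxy radical chain) should attack the only allylic methylene, C10, and carry it to the ketone, the other allylic position C7 being a hindered methine.

Step 6
Reactants: 7 enone lactone
Product: 8 C1-phenylthio enone lactone (epimers at C1)
Conditions: LiN(iPr)2, THF, −78 °C; PhSO2SPh, −78 °C
Reagents that add atoms: S-phenyl benzenethiosulfonate O=S(=O)(Sc1ccccc1)c1ccccc1
Why: Kinetic α′-deprotonation can occur only at C1, since the other α-carbon C9 is vinylic, and sulfenylation of the lithium enolate marks C1 for the transposition of the unsaturation.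

Step 7
Reactants: 8 C1-phenylthio enone lactone
Product: 9 saturated C1-phenylthio ketone lactone (epimers at C1)
Conditions: [(Ph3P)CuH]6 (0.4 equiv), H2O, benzene, rt
Reagents that add atoms: none
Why: Conjugate reduction by the copper hydride saturates C8=C9 and should leave the ketone, the sulfide and the lactone untouched.

Step 8
Reactants: 9 saturated C1-phenylthio ketone lactone
Product: 11 enone lactone with C1=C5 (3-methyl-3,3a,4,5-tetrahydro-2H-cyclohepta[b]furan-2,6(8aH)-dione), via sulfoxide 10 (not isolated)
Conditions: mCPBA (1 equiv), CH2Cl2, −78 °C; then CaCO3, toluene, 110 °C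
Reagents that add atoms: none
Why: Sulfoxide syn-elimination can take its hydrogen only from C5 and so moves the enone unsaturation regiospecifically to C1=C5.

Step 9
Reactants: 12 (S)-2,2-dimethyl-1,3-dioxolane-4-carbaldehyde
Product: 13 (R)-4-ethynyl-2,2-dimethyl-1,3-dioxolane
Conditions: dimethyl (1-diazo-2-oxopropyl)phosphonate, K2CO3, MeOH, 0 °C → rt
Reagents that add atoms: dimethyl (1-diazo-2-oxopropyl)phosphonate CC(=O)C(=[N+]=[N-])P(=O)(OC)OC
Why: Ohira–Bestmann (Seyferth–Gilbert) homologation converts the aldehyde into the terminal alkyne under conditions mild enough to keep the α-oxygenated stereocentre, the later C3.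

Step 10
Reactants: 13 (R)-4-ethynyl-2,2-dimethyl-1,3-dioxolane
Product: 14 (R)-but-3-yne-1,2-diol
Conditions: AcOH/H2O (4:1), 40 °C
Reagents that add atoms: none
Why: Acid-catalysed acetal hydrolysis frees the diol without touching the stereocentre.

Step 11
Reactants: 14 (R)-but-3-yne-1,2-diol
Product: 16 (R)-1-chlorobut-3-yn-2-ol, via primary tosylate 15 (not isolated)
Conditions: TsCl, Bu2SnO (cat.), Et3N, CH2Cl2, 0 °C; then LiCl, DMF, 60 °C
Reagents that add atoms: lithium chloride [Li+].[Cl-]
Why: Stannylene-acetal-catalysed sulfonylation is selective for the primary hydroxyl, and SN2 displacement by chloride at that primary carbon leaves the stereocentre untouched.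

Step 12
Reactants: 16 (R)-1-chlorobut-3-yn-2-ol
Product: 17 (R)-tert-butyl[(1-chlorobut-3-yn-2-yl)oxy]dimethylsilane
Conditions: TBSCl, imidazole, DMF, rt
Reagents that add atoms: tert-butyldimethylsilyl chloride CC(C)(C)[Si](C)(C)Cl
Why: Silylation of the secondary propargylic alcohol gives an ether that should survive the organometallic and basic steps ahead.

Step 13
Reactants: 17 (R)-tert-butyl[(1-chlorobut-3-yn-2-yl)oxy]dimethylsilane
Product: 18 (R)-2-[4-chloro-3-(tert-butyldimethylsilyloxy)but-1-en-2-yl]-4,4,5,5-tetramethyl-1,3,2-dioxaborolane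
Conditions: (SIMes)CuCl (SIMes = 1,3-dimesitylimidazolidin-2-ylidene, 5 mol%), NaOtBu (5 mol%), B2pin2, MeOH, THF, rt
Reagents that add atoms: bis(pinacolato)diboron CC1(C)OB(OC1(C)C)B1OC(C)(C)C(C)(C)O1
Why: Copper-catalysed protoboration of the terminal alkyne (syn addition of Cu–B, then protonation by methanol) with an N-aryl carbene ligand and a propargylic ether should place boron on the internal carbon and give the 1,1-disubstituted alkenylboronate.

Step 14
Reactants: 11 enone lactone with C1=C5; 18 alkenylboronate
Product: 19 chloro ketone lactone (C10 ketone; C5 carries the (R)-4-chloro-3-(tert-butyldimethylsilyloxy)but-1-en-2-yl group trans to the C6 oxygen)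
Conditions: [Rh(cod)OH]2 (3 mol%), KOH (0.5 equiv), 1,4-dioxane/H2O (10:1), 50 °C; work-up at pH 3
Reagents that add atoms: none
Why: Rhodium-catalysed conjugate addition of the alkenylboronate (Hayashi–Miyaura reaction) forms C4–C5, the alkenyl group entering on the enone face opposite the cis-fused lactone so that C5 is set trans to the C6 oxygen, and it avoids copper reagents that would cleave the γ-acyloxy enone reductively.

Step 15
Reactants: 19 chloro ketone lactone
Product: 21 trans-fused tricyclic ketone (C10 ketone; H-1 and H-5 trans; C3 silyl ether; C4 methylene; C6/C12 lactone), via cis-fused ketone 20 (not isolated)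
Conditions: KOtBu (1.5 equiv), t-BuOH/THF (1:4), 0 °C → rt; work-up at pH 3
Reagents that add atoms: none
Why: tert-Butoxide deprotonates the C10 ketone reversibly and the enolate toward C1 displaces the primary chloride at C2 (intramolecular SN2 C-alkylation); the closest known reaction type is the methylenecyclopentane annulation in which a 2-(chloroalkyl)vinyl metal is added to a cyclic enone and the ring is then closed by enolate alkylation. The five-membered ring closes in the 5-(enolexo)-exo-tet mode, while alkylation through the C9 enolate would need a bridged seven-membered ring and O-alkylation a strained bridged enol ether, so neither should compete. C1 is the only new stereocentre: closure is expected cis to the C5 side arm (cis-fused ketone 20), and the same alkoxide then equilibrates C1 through the C10 enolate to the trans-fused ketone, which should be the more stable epimer because both ring-fusion bonds are then pseudo-equatorial on the cycloheptanone, as in other hydroazulenones with the carbonyl next to the ring fusion in the seven-membered ring. C3 comes in intact from the glyceraldehyde-derived fragment, C5 cannot epimerize, and C11, although enolizable, keeps its methyl on the convex face of the lactone, which is also its thermodynamic position. The step needs C- over O-alkylation, the C1 over the C9 enolate and the trans ring fusion; ring size secures the first two and reversible enolization next to the C10 carbonyl the third.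

Step 16
Reactants: 21 trans-fused tricyclic ketone
Product: 22 C9 hydroxy ketone (hydroxyl on the face of H-1)
Conditions: KN(SiMe3)2, THF, −78 °C; 2-(phenylsulfonyl)-3-phenyloxaziridine, −78 °C; NH4Cl
Reagents that add atoms: 2-(phenylsulfonyl)-3-phenyloxaziridine O=S(=O)(c1ccccc1)N1OC1c1ccccc1
Why: Kinetic deprotonation should occur at the C9 methylene (C1 is a ring-fusion methine, C11 a less acidic lactone α-carbon), and electrophilic hydroxylation of the potassium enolate by the N-sulfonyloxaziridine is expected on the face away from the C2 methylene on C1 and the lactone carbon on C7, which sets C9.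

Step 17
Reactants: 22 C9 hydroxy ketone
Product: 23 C9 tert-butyldimethylsilyl ether of 22
Conditions: TBSOTf, 2,6-lutidine, CH2Cl2, −78 → 0 °C
Reagents that add atoms: tert-butyldimethylsilyl trifluoromethanesulfonate CC(C)(C)[Si](C)(C)OS(=O)(=O)C(F)(F)F
Why: Silylation under non-enolizing conditions protects the α-hydroxy ketone before olefination.

Step 18
Reactants: 23 bis-silyl ketone lactone
Product: 24 C10 methylene compound (both exocyclic methylenes in place)
Conditions: Zn, CH2Br2, TiCl4, THF/CH2Cl2, 0 °C → rt
Reagents that add atoms: dibromomethane BrCBr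
Why: Takai–Lombardo methylenation uses a non-basic titanium–methylene reagent that should olefinate the hindered ketone without epimerizing C1 or C9 and without attacking the lactone.

Step 19
Reactants: 24 C10 methylene compound
Product: 25 lactol (anomers at C12)
Conditions: iBu2AlH, CH2Cl2, −78 °C
Reagents that add atoms: none
Why: Half-reduction of the γ-lactone at low temperature stops at the lactol, which is the masked C12 aldehyde with the C6 oxygen released.

Step 20
Reactants: 25 lactol
Product: 26 C6,C12-diol with an allyl group on C12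
Conditions: (−)-Ipc2B(allyl), Et2O, −78 °C → rt; then NaOH, H2O2
Reagents that add atoms: (−)-B-allyldiisopinocampheylborane C=CCB([C@@H]1C[C@@H]2C[C@H]([C@H]1C)C2(C)C)[C@@H]1C[C@@H]2C[C@H]([C@H]1C)C2(C)C
Why: Brown allylboration of the open hydroxy-aldehyde form of the lactol sets C12 under reagent control through a chair transition state, in the sense that the Felkin–Anh preference of the α-methyl aldehyde should reinforce (C12 oxygen syn to the C11 methyl).

Step 21
Reactants: 26 diol
Product: 27 C12 acetate
Conditions: Ac2O, pyridine, CH2Cl2, −20 → 0 °C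
Reagents that add atoms: acetic anhydride CC(=O)OC(C)=O
Why: Acylation should select the open-chain C12 hydroxyl over the C6 hydroxyl, which is flanked by the ring-fusion carbon C5 and the branched C7.

Step 22
Reactants: 27 C12 acetate
Product: 28 bis-silyl ether of the target
Conditions: second-generation Grubbs catalyst (5 mol%), 2-methyl-2-butene/CH2Cl2, 40 °C
Reagents that add atoms: 2-methyl-2-butene CC=C(C)C
Why: Olefin cross-metathesis turns the monosubstituted allyl terminus into the trisubstituted alkene, while the two hindered 1,1-disubstituted ring methylenes should not take part.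

Step 23
Reactants: 28 bis-silyl ether of the target
Product: 29 target (CNP0210891.3)
Conditions: HF·pyridine, pyridine, THF, 0 °C → rt
Reagents that add atoms: none
Why: Buffered fluoride desilylation frees the C3 and C9 allylic alcohols and should not cleave or migrate the C12 acetate.

**Compound list**
1 | cyclohepta-1,3-diene | C1=CC=CCCC1 | starting material
2 | cis-cyclohept-2-ene-1,4-diyl diacetate (meso) | CC(=O)O[C@H]1C=C[C@@H](OC(C)=O)CCC1 | intermediate
3 | (1S,4R)-4-hydroxycyclohept-2-en-1-yl acetate | O[C@H]1C=C[C@@H](OC(C)=O)CCC1 | intermediate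
4 | ethyl 2-(cis-7-acetoxycyclohept-2-en-1-yl)acetate (not isolated) | CCOC(=O)C[C@@H]1C=CCCC[C@@H]1OC(C)=O | intermediate
5 | (3aR,8aS)-3,3a,6,7,8,8a-hexahydro-2H-cyclohepta[b]furan-2-one (cis-fused lactone) | O=C1C[C@@H]2C=CCCC[C@@H]2O1 | intermediate
6 | (3S,3aS,8aS)-3-methyl-3,3a,6,7,8,8a-hexahydro-2H-cyclohepta[b]furan-2-one | O=C1[C@@H](C)[C@@H]2C=CCCC[C@@H]2O1 | intermediate
7 | enone lactone, C10 ketone with C8=C9 | O=C1[C@@H](C)[C@@H]2C=CC(=O)CC[C@@H]2O1 | intermediate
8 | C1-phenylthio enone lactone (epimers at C1) | O=C1[C@@H](C)[C@@H]2C=CC(=O)C(Sc3ccccc3)C[C@@H]2O1 | intermediate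
9 | saturated C1-phenylthio ketone lactone (epimers at C1) | O=C1[C@@H](C)[C@@H]2CCC(=O)C(Sc3ccccc3)C[C@@H]2O1 | intermediate
10 | C1 sulfoxide of 9 (not isolated) | O=C1[C@@H](C)[C@@H]2CCC(=O)C(S(=O)c3ccccc3)C[C@@H]2O1 | intermediate
11 | enone lactone, C10 ketone with C1=C5 | O=C1[C@@H](C)[C@@H]2CCC(=O)C=C[C@@H]2O1 | intermediate
12 | (S)-2,2-dimethyl-1,3-dioxolane-4-carbaldehyde | O=C[C@@H]1COC(C)(C)O1 | starting material
13 | (R)-4-ethynyl-2,2-dimethyl-1,3-dioxolane | C#C[C@@H]1COC(C)(C)O1 | intermediate
14 | (R)-but-3-yne-1,2-diol | C#C[C@H](CO)O | intermediate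
15 | (R)-2-hydroxybut-3-yn-1-yl 4-methylbenzenesulfonate (not isolated) | C#C[C@H](COS(=O)(=O)c1ccc(C)cc1)O | intermediate
16 | (R)-1-chlorobut-3-yn-2-ol | C#C[C@H](CCl)O | intermediate
17 | (R)-tert-butyl[(1-chlorobut-3-yn-2-yl)oxy]dimethylsilane | C#C[C@H](CCl)O[Si](C)(C)C(C)(C)C | intermediate
18 | (R)-2-[4-chloro-3-(tert-butyldimethylsilyloxy)but-1-en-2-yl]-4,4,5,5-tetramethyl-1,3,2-dioxaborolane | C=C(B1OC(C)(C)C(C)(C)O1)[C@H](CCl)O[Si](C)(C)C(C)(C)C | intermediate
19 | chloro ketone lactone (side arm on C5 trans to the C6 oxygen) | C=C([C@H](CCl)O[Si](C)(C)C(C)(C)C)[C@@H]1CC(=O)CC[C@H]2[C@H](C)C(=O)O[C@@H]12 | intermediate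
20 | cis-fused tricyclic ketone, C1 epimer of 21 (not isolated) | C=C1[C@@H](O[Si](C)(C)C(C)(C)C)C[C@@H]2C(=O)CC[C@H]3[C@H](C)C(=O)O[C@H]3[C@H]12 | intermediate
21 | trans-fused tricyclic ketone | C=C1[C@@H](O[Si](C)(C)C(C)(C)C)C[C@H]2C(=O)CC[C@H]3[C@H](C)C(=O)O[C@H]3[C@H]12 | intermediate
22 | C9 hydroxy ketone | C=C1[C@@H](O[Si](C)(C)C(C)(C)C)C[C@H]2C(=O)[C@H](O)C[C@H]3[C@H](C)C(=O)O[C@H]3[C@H]12 | intermediate
23 | C3,C9 bis(tert-butyldimethylsilyl) ether ketone | C=C1[C@@H](O[Si](C)(C)C(C)(C)C)C[C@H]2C(=O)[C@H](O[Si](C)(C)C(C)(C)C)C[C@H]3[C@H](C)C(=O)O[C@H]3[C@H]12 | intermediate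
24 | C10 methylene lactone | C=C1[C@@H](O[Si](C)(C)C(C)(C)C)C[C@H]2C(=C)[C@H](O[Si](C)(C)C(C)(C)C)C[C@H]3[C@H](C)C(=O)O[C@H]3[C@H]12 | intermediate
25 | lactol (anomers at C12) | C=C1[C@@H](O[Si](C)(C)C(C)(C)C)C[C@H]2C(=C)[C@H](O[Si](C)(C)C(C)(C)C)C[C@H]3[C@H](C)C(O)O[C@H]3[C@H]12 | intermediate
26 | C6,C12-diol with C12 allyl | C=C1[C@H]2[C@H](O)[C@H]([C@H](C)[C@H](CC=C)O)C[C@@H](O[Si](C)(C)C(C)(C)C)C(=C)[C@@H]2C[C@@H]1O[Si](C)(C)C(C)(C)C | intermediate
27 | C12 acetate | C=C1[C@H]2[C@H](O)[C@H]([C@H](C)[C@H](CC=C)OC(C)=O)C[C@@H](O[Si](C)(C)C(C)(C)C)C(=C)[C@@H]2C[C@@H]1O[Si](C)(C)C(C)(C)C | intermediate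
28 | C3,C9 bis(tert-butyldimethylsilyl) ether of the target | C=C1[C@H]2[C@H](O)[C@H]([C@H](C)[C@H](CC=C(C)C)OC(C)=O)C[C@@H](O[Si](C)(C)C(C)(C)C)C(=C)[C@@H]2C[C@@H]1O[Si](C)(C)C(C)(C)C | intermediate
29 | CNP0210891.3 | C=C1[C@H]2[C@H](O)[C@H]([C@H](C)[C@H](CC=C(C)C)OC(C)=O)C[C@@H](O)C(=C)[C@@H]2C[C@@H]1O | target

**Totals.** 23 steps in all; longest linear sequence 18 steps (steps 1–8 and 14–23); the alkenylboronate fragment takes steps 9–13.

**Steps most likely to fail**

1. Step 15 (key step). The ring-fusion equilibrium at C1 may not settle on the trans ketone while the cycloheptanone is clamped by the cis-fused lactone, and tert-butoxide may open the lactone so that the C6 alkoxide attacks the chloride. The fallback sets out from 19 and comes back at 21: the lactone is opened with Me2AlN(OMe)Me to the hydroxy Weinreb amide F1, and the C6 hydroxyl is silylated with TESOTf and 2,6-lutidine to the triethylsilyl ether F2. Cyclization and equilibration with KOtBu are then run on this unclamped cycloheptanone, which should give the trans-fused ketone F3. Camphorsulfonic acid in MeOH removes the triethylsilyl group, and warming with the same acid in toluene closes the γ-hydroxy amide back to the lactone 21.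

2. Step 14. Transmetalation and insertion of the hindered 1,1-disubstituted alkenylboronate may be slow, so that protodeboronation or β-silyloxy elimination from the alkenylrhodium species takes over. The fallback sets out from 18 (with 11) and comes back at 19: iododeboronation of 18 (NaOMe, then ICl) gives the (S)-alkenyl iodide F4. A reductive Heck reaction of F4 with enone 11 (Pd(OAc)2, HCO2Na, Et3N, Bu4NCl, DMF, 60 °C) forms the same C4–C5 bond through an alkenylpalladium species, and formate reduction of the palladium enolate gives 19.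

3. Step 16. Oxygen transfer to the C9 enolate may show poor facial selectivity, or enolization may compete at C1. The fallback sets out from 21 and comes back at 24: methylenation of 21 first (Zn, CH2Br2, TiCl4) gives the C10 methylene compound F5, and allylic oxidation with SeO2 (cat.) and t-BuOOH converts the C9 methylene into the allylic alcohol F6. Should this alcohol have the wrong configuration, Dess–Martin oxidation gives the α-methylene ketone F7, and reduction with NaBH4/CeCl3 delivers hydride from the face that oxygen had used, giving the epimeric alcohol F8 with the target configuration. Silylation of F8 with TBSOTf and 2,6-lutidine gives 24.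

**Further compounds**
F1 | step 15 | hydroxy Weinreb amide from lactone opening of 19 (C6 hydroxyl free) | C=C([C@H](CCl)O[Si](C)(C)C(C)(C)C)[C@@H]1CC(=O)CC[C@@H]([C@H](C)C(=O)N(C)OC)[C@H]1O
F2 | step 15 | C6 triethylsilyl ether of F1 | C=C([C@H](CCl)O[Si](C)(C)C(C)(C)C)[C@@H]1CC(=O)CC[C@@H]([C@H](C)C(=O)N(C)OC)[C@H]1O[Si](CC)(CC)CC
F3 | step 15 | trans-fused C10 ketone with C6 triethylsilyl ether and C12 Weinreb amide | C=C1[C@H]2[C@H](O[Si](CC)(CC)CC)[C@H]([C@H](C)C(=O)N(C)OC)CCC(=O)[C@@H]2C[C@@H]1O[Si](C)(C)C(C)(C)C
F4 | step 14 | (S)-tert-butyl[(1-chloro-3-iodobut-3-en-2-yl)oxy]dimethylsilane | C=C(I)[C@H](CCl)O[Si](C)(C)C(C)(C)C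
F5 | step 16 | C10 methylene lactone without C9 oxygen | C=C1[C@@H](O[Si](C)(C)C(C)(C)C)C[C@H]2C(=C)CC[C@H]3[C@H](C)C(=O)O[C@H]3[C@H]12
F6 | step 16 | C9 allylic alcohol (configuration at C9 as formed) | C=C1[C@@H](O[Si](C)(C)C(C)(C)C)C[C@H]2C(=C)C(O)C[C@H]3[C@H](C)C(=O)O[C@H]3[C@H]12
F7 | step 16 | C9 ketone (α-methylene ketone) | C=C1[C@@H](O[Si](C)(C)C(C)(C)C)C[C@H]2C(=C)C(=O)C[C@H]3[C@H](C)C(=O)O[C@H]3[C@H]12
F8 | step 16 | C9 alcohol with the target configuration | C=C1[C@@H](O[Si](C)(C)C(C)(C)C)C[C@H]2C(=C)[C@H](O)C[C@H]3[C@H](C)C(=O)O[C@H]3[C@H]12
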